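**Strategy.** The only ring, cyclohexa-2,5-diene-1,4-dione C1–C6, is made last by strain-release ring expansion. Ring atoms C4(=O)–C5(OMe)=C6(H)–C1(=O) are carried by a squarate-derived cyclobutenone, in which C1 and C4 share a bond absent from the target, and C2(Me)=C3(side chain) by an alkenyl group on its carbinol carbon C4. Heating breaks the C1–C4 bond to give a dienylketene; 6π-electrocyclisation forms C1–C2, the dienone enolises, and oxidation in the same flask gives the quinone. The precursor is a 4-alkenyl-4-hydroxy-3-methoxycyclobutenone holding the complete side chain, whose four syn methyl stereocentres come from iterated zirconium-catalysed asymmetric carboalumination.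

Key step: step 10

Assumption: with one enantiomer of (NMI)2ZrCl2 [bis(1-neomenthylindenyl)zirconium dichloride], ethyl- and methylalumination of a 1-alkene occur on the same alkene face; step 5 therefore uses the (+)-complex, because there the added ethyl group becomes the chain end and the CH2–Al carbon becomes the methyl branch.

Step 1
Reactants: 1 dec-9-en-1-ol
Product: 2 tert-butyl(dec-9-en-1-yloxy)dimethylsilane
Conditions: TBSCl, imidazole, CH2Cl2, 23 °C
Reagents that add atoms: tert-butyldimethylsilyl chloride, CC(C)(C)[Si](C)(C)Cl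
Why: Imidazole-promoted silylation of the primary alcohol masks the hydroxyl for the organoaluminium steps that follow.

Step 2
Reactants: 2 tert-butyl(dec-9-en-1-yloxy)dimethylsilane, 3 vinyl bromide
Product: 6 tert-butyldimethyl{[(9R)-9-methyldodec-11-en-1-yl]oxy}silane, via alkyldimethylalane 4 (not isolated), via alkylzinc triflate 5 (not isolated)
Conditions: Me3Al, methylaluminoxane (MeAlO)n, (−)-(NMI)2ZrCl2 (5 mol%), CH2Cl2, 0 → 23 °C; evaporate; Zn(OTf)2, DMF, 70 °C; then 3, PdCl2(DPEphos) (3 mol%), i-Bu2AlH (6 mol%), 23 °C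
Reagents that add atoms: trimethylaluminium, C[Al](C)C
Why: Zirconium-catalysed asymmetric carboalumination (ZACA) places methyl on the internal alkene carbon with the face chosen by the chiral zirconocene, setting C9 as R, and Al-to-Zn transmetalation with Negishi vinylation then delivers the next terminal alkene without touching that centre.

Step 3
Reactants: 6 tert-butyldimethyl{[(9R)-9-methyldodec-11-en-1-yl]oxy}silane, 3 vinyl bromide
Product: 9 tert-butyl{[(9R,11S)-9,11-dimethyltetradec-13-en-1-yl]oxy}dimethylsilane, via alkyldimethylalane 7 (not isolated), via alkylzinc triflate 8 (not isolated)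
Conditions: Me3Al, methylaluminoxane (MeAlO)n, (−)-(NMI)2ZrCl2 (5 mol%), CH2Cl2, 0 → 23 °C; evaporate; Zn(OTf)2, DMF, 70 °C; then 3, PdCl2(DPEphos) (3 mol%), i-Bu2AlH (6 mol%), 23 °C
Reagents that add atoms: trimethylaluminium, C[Al](C)C
Why: The same ZACA–Negishi vinylation tandem sets C11 under catalyst control by the same zirconocene enantiomer, which should give the 9,11-syn isomer (the descriptor reads 11S only because the allyl group ranks below the branched chain), the anti isomer being removed by chromatography.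

Step 4
Reactants: 9 tert-butyl{[(9R,11S)-9,11-dimethyltetradec-13-en-1-yl]oxy}dimethylsilane, 3 vinyl bromide
Product: 12 tert-butyldimethyl{[(9R,11R,13S)-9,11,13-trimethylhexadec-15-en-1-yl]oxy}silane, via alkyldimethylalane 10 (not isolated), via alkylzinc triflate 11 (not isolated)
Conditions: Me3Al, methylaluminoxane (MeAlO)n, (−)-(NMI)2ZrCl2 (5 mol%), CH2Cl2, 0 → 23 °C; evaporate; Zn(OTf)2, DMF, 70 °C; then 3, PdCl2(DPEphos) (3 mol%), i-Bu2AlH (6 mol%), 23 °C
Reagents that add atoms: trimethylaluminium, C[Al](C)C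
Why: A third ZACA–Negishi vinylation sets C13 by catalyst control with the same zirconocene enantiomer and should give the all-syn 9,11,13-trimethyl array.

Step 5
Reactants: 12 tert-butyldimethyl{[(9R,11R,13S)-9,11,13-trimethylhexadec-15-en-1-yl]oxy}silane
Product: 14 tert-butyldimethyl{[(9R,11R,13S,15S)-9,11,13,15-tetramethylheptadecyl]oxy}silane, via alkyldiethylalane 13 (not isolated)
Conditions: Et3Al, isobutylaluminoxane (i-BuAlO)n (cat.), (+)-(NMI)2ZrCl2 (5 mol%), CH2Cl2, 0 → 23 °C; then H2O, 0 °C, aq. Rochelle salt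
Reagents that add atoms: triethylaluminium, CC[Al](CC)CC
Why: ZACA ethylalumination puts ethyl on the internal carbon and aluminium on the terminus, and protonolysis turns CH2–Al into the C15 methyl group, so that the opposite catalyst enantiomer sets C15 as S, syn to C13.

Step 6
Reactants: 14 tert-butyldimethyl{[(9R,11R,13S,15S)-9,11,13,15-tetramethylheptadecyl]oxy}silane
Product: 15 (9R,11R,13S,15S)-1-bromo-9,11,13,15-tetramethylheptadecane
Conditions: Ph3PBr2, CH2Cl2, 23 °C
Reagents that add atoms: triphenylphosphine dibromide, BrP(Br)(c1ccccc1)(c1ccccc1)c1ccccc1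
Why: Triphenylphosphine dibromide converts a primary silyl ether directly into the bromide (Appel-type substitution through an alkoxyphosphonium ion), with no stereocentre involved.

Step 7
Reactants: 15 (9R,11R,13S,15S)-1-bromo-9,11,13,15-tetramethylheptadecane, 16 1,1-dibromoprop-1-ene
Product: 18 (2Z,12R,14R,16S,18S)-3-bromo-12,14,16,18-tetramethylicos-2-ene, via alkylzinc bromide 17 (not isolated)
Conditions: Zn dust, I2 (5 mol%), DMA, 80 °C; then 16 (1.5 equiv), PdCl2(DPEphos) (3 mol%), THF, 0 → 23 °C
Reagents that add atoms: none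
Why: Zinc inserts into the primary C–Br bond and the alkylzinc bromide undergoes Negishi coupling in which zerovalent palladium adds to the less hindered C–Br bond of 16 (trans to the methyl group), so that one alkyl group enters and the (Z)-bromoalkene should result.

Step 8
Reactants: 19 dimethyl squarate
Product: 21 3-methoxycyclobut-3-ene-1,2-dione, via hydroxycyclobutenone 20 (not isolated)
Conditions: LiAlH(O-t-Bu)3, THF, −78 → −20 °C; then conc. HCl, CH2Cl2, 23 °C
Reagents that add atoms: water, O
Why: Hydride adds 1,2 to one squarate carbonyl, and acid then ionises the allylic alcohol and hydrolyses the vinylogous oxocarbenium ion with loss of methanol (1,2-carbonyl transposition), giving the semisquarate.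

Step 9
Reactants: 18 (2Z,12R,14R,16S,18S)-3-bromo-12,14,16,18-tetramethylicos-2-ene, 21 3-methoxycyclobut-3-ene-1,2-dione
Product: 23 4-hydroxy-3-methoxy-4-[(2Z,12R,14R,16S,18S)-12,14,16,18-tetramethylicos-2-en-3-yl]cyclobut-2-en-1-one (both C4 epimers), via alkenyllithium 22 (not isolated)
Conditions: t-BuLi (2 equiv), THF/Et2O, −78 °C; then 21, THF, −78 °C; aq. NH4Cl
Reagents that add atoms: none
Why: Bromine–lithium exchange proceeds with retention and the alkenyllithium adds 1,2 to the more electrophilic carbonyl of 21 (the one next to the methoxy-bearing carbon, outside the vinylogous ester), which fixes OMe/H against chain/methyl in the later ring; the new carbinol centre forms as both epimers and is destroyed in step 10.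

Step 10
Reactants: 23 4-hydroxy-3-methoxy-4-[(2Z,12R,14R,16S,18S)-12,14,16,18-tetramethylicos-2-en-3-yl]cyclobut-2-en-1-one
Product: 27 5-methoxy-2-methyl-3-[(9R,11R,13S,15S)-9,11,13,15-tetramethylheptadecyl]cyclohexa-2,5-diene-1,4-dione (target), via dienylketene 24 (not isolated), via cyclohexadienone 25 (not isolated), via hydroquinone 26 (not isolated)
Conditions: PhMe (degassed), 110 °C; cool; then Ag2O, Na2SO4, 23 °C
Reagents that add atoms: none
Why: Heating triggers conrotatory 4π-electrocyclic opening of the strained cyclobutenone at its C1–C4 bond, the hydroxyl rotating outward so that the alkenyl group faces the ketene in dienylketene 24. Thermal disrotatory 6π-electrocyclisation then joins the ketene carbon C1 to the alkene terminus (the C1–C2 bond of the six-membered ring) to give cyclohexadienone 25, which enolises to hydroquinone 26 and is oxidised by Ag2O to the quinone. The closest known reaction type is the Moore rearrangement of 4-alkenyl-4-hydroxycyclobutenones. No new stereocentre survives: the carbinol centre of 23 and C6 of 25 become sp2, and the four side-chain centres are remote and untouched. The step needs torquoselectivity (hydroxyl outward, since inward rotation would let the hydroxyl trap the ketene as a furanone) and a fixed substituent pattern, both secured by the substrate through the donor hydroxyl on C4 and the positions of OMe, H, methyl and chain set in step 9. Either alkene geometry converges on 26.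

**Compound list**

1 | dec-9-en-1-ol | OCCCCCCCCC=C | starting material
2 | tert-butyl(dec-9-en-1-yloxy)dimethylsilane | C=CCCCCCCCCO[Si](C)(C)C(C)(C)C | intermediate
3 | vinyl bromide | C=CBr | starting material
4 | [(2R)-10-(tert-butyldimethylsilyloxy)-2-methyldecyl]dimethylalane | C[Al](C)C[C@H](C)CCCCCCCCO[Si](C)(C)C(C)(C)C | intermediate
5 | [(2R)-10-(tert-butyldimethylsilyloxy)-2-methyldecyl]zinc triflate | FC(F)(F)S(=O)(=O)O[Zn]C[C@H](C)CCCCCCCCO[Si](C)(C)C(C)(C)C | intermediate
6 | tert-butyldimethyl{[(9R)-9-methyldodec-11-en-1-yl]oxy}silane | C=CC[C@H](C)CCCCCCCCO[Si](C)(C)C(C)(C)C | intermediate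
7 | [(2R,4R)-12-(tert-butyldimethylsilyloxy)-2,4-dimethyldodecyl]dimethylalane | C[Al](C)C[C@H](C)C[C@H](C)CCCCCCCCO[Si](C)(C)C(C)(C)C | intermediate
8 | [(2R,4R)-12-(tert-butyldimethylsilyloxy)-2,4-dimethyldodecyl]zinc triflate | FC(F)(F)S(=O)(=O)O[Zn]C[C@H](C)C[C@H](C)CCCCCCCCO[Si](C)(C)C(C)(C)C | intermediate
9 | tert-butyl{[(9R,11S)-9,11-dimethyltetradec-13-en-1-yl]oxy}dimethylsilane (9,11-syn) | C=CC[C@H](C)C[C@H](C)CCCCCCCCO[Si](C)(C)C(C)(C)C | intermediate
10 | [(2R,4R,6R)-14-(tert-butyldimethylsilyloxy)-2,4,6-trimethyltetradecyl]dimethylalane | C[Al](C)C[C@H](C)C[C@H](C)C[C@H](C)CCCCCCCCO[Si](C)(C)C(C)(C)C | intermediate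
11 | [(2R,4R,6R)-14-(tert-butyldimethylsilyloxy)-2,4,6-trimethyltetradecyl]zinc triflate | FC(F)(F)S(=O)(=O)O[Zn]C[C@H](C)C[C@H](C)C[C@H](C)CCCCCCCCO[Si](C)(C)C(C)(C)C | intermediate
12 | tert-butyldimethyl{[(9R,11R,13S)-9,11,13-trimethylhexadec-15-en-1-yl]oxy}silane (all-syn) | C=CC[C@H](C)C[C@H](C)C[C@H](C)CCCCCCCCO[Si](C)(C)C(C)(C)C | intermediate
13 | diethyl[(2S,4R,6R,8R)-16-(tert-butyldimethylsilyloxy)-2-ethyl-4,6,8-trimethylhexadecyl]alane | CC[Al](CC)C[C@@H](CC)C[C@H](C)C[C@H](C)C[C@H](C)CCCCCCCCO[Si](C)(C)C(C)(C)C | intermediate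
14 | tert-butyldimethyl{[(9R,11R,13S,15S)-9,11,13,15-tetramethylheptadecyl]oxy}silane | CC[C@H](C)C[C@H](C)C[C@H](C)C[C@H](C)CCCCCCCCO[Si](C)(C)C(C)(C)C | intermediate
15 | (9R,11R,13S,15S)-1-bromo-9,11,13,15-tetramethylheptadecane | CC[C@H](C)C[C@H](C)C[C@H](C)C[C@H](C)CCCCCCCCBr | intermediate
16 | 1,1-dibromoprop-1-ene | CC=C(Br)Br | starting material
17 | [(9R,11R,13S,15S)-9,11,13,15-tetramethylheptadecyl]zinc bromide | CC[C@H](C)C[C@H](C)C[C@H](C)C[C@H](C)CCCCCCCC[Zn]Br | intermediate
18 | (2Z,12R,14R,16S,18S)-3-bromo-12,14,16,18-tetramethylicos-2-ene | CC[C@H](C)C[C@H](C)C[C@H](C)C[C@H](C)CCCCCCCC/C(Br)=C/C | intermediate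
19 | dimethyl squarate (3,4-dimethoxycyclobut-3-ene-1,2-dione) | COC1=C(OC)C(=O)C1=O | starting material
20 | 4-hydroxy-2,3-dimethoxycyclobut-2-en-1-one (racemic) | COC1=C(OC)C(O)C1=O | intermediate
21 | 3-methoxycyclobut-3-ene-1,2-dione | COC1=CC(=O)C1=O | intermediate
22 | [(2E,12R,14R,16S,18S)-12,14,16,18-tetramethylicos-2-en-3-yl]lithium (lithium cis to the C1 methyl) | CC[C@H](C)C[C@H](C)C[C@H](C)C[C@H](C)CCCCCCCC/C([Li])=C/C | intermediate
23 | 4-hydroxy-3-methoxy-4-[(2Z,12R,14R,16S,18S)-12,14,16,18-tetramethylicos-2-en-3-yl]cyclobut-2-en-1-one (both C4 epimers) | CC[C@H](C)C[C@H](C)C[C@H](C)C[C@H](C)CCCCCCCC/C(=C/C)C1(O)C(=O)C=C1OC | intermediate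
24 | (3Z,5Z)-4-hydroxy-3-methoxy-5-[(9R,11R,13S,15S)-9,11,13,15-tetramethylheptadecyl]hepta-1,3,5-trien-1-one | CC[C@H](C)C[C@H](C)C[C@H](C)C[C@H](C)CCCCCCCC/C(=C/C)/C(O)=C(OC)\C=C=O | intermediate
25 | 4-hydroxy-3-methoxy-6-methyl-5-[(9R,11R,13S,15S)-9,11,13,15-tetramethylheptadecyl]cyclohexa-2,4-dien-1-one (both C6 epimers) | CC[C@H](C)C[C@H](C)C[C@H](C)C[C@H](C)CCCCCCCCC1=C(O)C(OC)=CC(=O)C1C | intermediate
26 | 5-methoxy-2-methyl-3-[(9R,11R,13S,15S)-9,11,13,15-tetramethylheptadecyl]benzene-1,4-diol | CC[C@H](C)C[C@H](C)C[C@H](C)C[C@H](C)CCCCCCCCc1c(C)c(O)cc(OC)c1O | intermediate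
27 | 5-methoxy-2-methyl-3-[(9R,11R,13S,15S)-9,11,13,15-tetramethylheptadecyl]cyclohexa-2,5-diene-1,4-dione | CC[C@H](C)C[C@H](C)C[C@H](C)C[C@H](C)CCCCCCCCC1=C(C)C(=O)C=C(OC)C1=O | target

**Step count.** Total: 10 steps. Longest linear sequence: 9 steps (steps 1–7, 9 and 10, from dec-9-en-1-ol); step 8 is a one-step side branch.

**Steps most likely to fail**

Step 10. The 6π-electrocyclisation may lose to other fates of the aldoketene: capture by the tertiary hydroxyl after inward rotation, oligomerisation, or hydrogen shift from the inward methyl group. The fallback sets out from 18 and returns at 27, closing the ring by a vinylketene–alkyne benzannulation instead. Bromine–lithium exchange on 18 (t-BuLi, −78 °C) and acylation with N-methoxy-N-methylacetamide should give (3Z)-3-[(9R,11R,13S,15S)-9,11,13,15-tetramethylheptadecyl]pent-3-en-2-one F1. Detrifluoroacetylative diazo transfer (LiN(SiMe3)2, CF3CO2CH2CF3, then MsN3, Et3N) should give (3Z)-1-diazo-3-[(9R,11R,13S,15S)-9,11,13,15-tetramethylheptadecyl]pent-3-en-2-one F2. Irradiation of F2 with methoxyethyne (photochemical Wolff rearrangement and Danheiser benzannulation, finished at 80 °C) should give 5-methoxy-2-methyl-3-[(9R,11R,13S,15S)-9,11,13,15-tetramethylheptadecyl]phenol F3. Its free para position is then oxidised with Fremy's salt (KSO3)2NO to 27.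

Step 9. Site selectivity may be lost with the small, base-sensitive methyl semisquarate: attack at the methoxy-bearing carbon with loss of methoxide, conjugate addition at the unsubstituted ring carbon, or proton abstraction. The fallback sets out from 18 and returns at 27, using the more robust isopropyl vinylogous ester and exchanging the alkoxy group at the end. 3-(Propan-2-yloxy)cyclobut-3-ene-1,2-dione F4 is made from diisopropyl squarate by the method of step 8. Alkenyllithium 22 (from 18 as in step 9) should add to it to give 4-hydroxy-3-(propan-2-yloxy)-4-[(2Z,12R,14R,16S,18S)-12,14,16,18-tetramethylicos-2-en-3-yl]cyclobut-2-en-1-one F5. Thermolysis in toluene and Ag2O oxidation as in step 10 should give 2-methyl-5-(propan-2-yloxy)-3-[(9R,11R,13S,15S)-9,11,13,15-tetramethylheptadecyl]cyclohexa-2,5-diene-1,4-dione F6. Acid-catalysed alkoxy exchange at the vinylogous ester carbon (MeOH, cat. H2SO4, 23 °C) then leads to 27.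

Step 5. Facial discrimination in the ethylalumination may be insufficient, or of the opposite sense to that assumed, giving a C15 epimer that is remote from any polar group and hard to remove. The fallback sets out from 12 and returns at 14, setting C15 by the same methylalumination used for C9, C11 and C13. ZACA of 12 with Me3Al and (−)-(NMI)2ZrCl2 should give [(2R,4R,6R,8R)-16-(tert-butyldimethylsilyloxy)-2,4,6,8-tetramethylhexadecyl]dimethylalane F7. Iodinolysis (I2, THF) should give tert-butyl{[(9R,11R,13R,15R)-16-iodo-9,11,13,15-tetramethylhexadecyl]oxy}dimethylsilane F8, which can be purified. Me2CuLi (Et2O, 0 °C) then installs the terminal methyl group to reach 14.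

**Further compounds**

F1 | step 10 | (3Z)-3-[(9R,11R,13S,15S)-9,11,13,15-tetramethylheptadecyl]pent-3-en-2-one | CC[C@H](C)C[C@H](C)C[C@H](C)C[C@H](C)CCCCCCCC/C(=C/C)C(C)=O
F2 | step 10 | (3Z)-1-diazo-3-[(9R,11R,13S,15S)-9,11,13,15-tetramethylheptadecyl]pent-3-en-2-one | CC[C@H](C)C[C@H](C)C[C@H](C)C[C@H](C)CCCCCCCC/C(=C/C)C(=O)C=[N+]=[N-]
F3 | step 10 | 5-methoxy-2-methyl-3-[(9R,11R,13S,15S)-9,11,13,15-tetramethylheptadecyl]phenol | CC[C@H](C)C[C@H](C)C[C@H](C)C[C@H](C)CCCCCCCCc1cc(OC)cc(O)c1C
F4 | step 9 | 3-(propan-2-yloxy)cyclobut-3-ene-1,2-dione | CC(C)OC1=CC(=O)C1=O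
F5 | step 9 | 4-hydroxy-3-(propan-2-yloxy)-4-[(2Z,12R,14R,16S,18S)-12,14,16,18-tetramethylicos-2-en-3-yl]cyclobut-2-en-1-one | CC[C@H](C)C[C@H](C)C[C@H](C)C[C@H](C)CCCCCCCC/C(=C/C)C1(O)C(=O)C=C1OC(C)C
F6 | step 9 | 2-methyl-5-(propan-2-yloxy)-3-[(9R,11R,13S,15S)-9,11,13,15-tetramethylheptadecyl]cyclohexa-2,5-diene-1,4-dione | CC[C@H](C)C[C@H](C)C[C@H](C)C[C@H](C)CCCCCCCCC1=C(C)C(=O)C=C(OC(C)C)C1=O
F7 | step 5 | [(2R,4R,6R,8R)-16-(tert-butyldimethylsilyloxy)-2,4,6,8-tetramethylhexadecyl]dimethylalane | C[Al](C)C[C@H](C)C[C@H](C)C[C@H](C)C[C@H](C)CCCCCCCCO[Si](C)(C)C(C)(C)C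
F8 | step 5 | tert-butyl{[(9R,11R,13R,15R)-16-iodo-9,11,13,15-tetramethylhexadecyl]oxy}dimethylsilane | IC[C@H](C)C[C@H](C)C[C@H](C)C[C@H](C)CCCCCCCCO[Si](C)(C)C(C)(C)C
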